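The upper flavan has a 3-deoxy C ring. C3 is a bare CH2 between C2 (bonded to O1 and ring B) and C4, which is doubly benzylic between C4a of ring A and C8 of the catechin A ring. Cutting C2–C3 and C4–C4a reveals an 8-vinylcatechin and an aryl oxocarbenium ion, ArO+=CH–Ar. One catalytic asymmetric oxa-Povarov reaction, a stepwise cationic [4+2], makes both bonds, closes the pyran ring and sets C2 and C4 as the 2,4-cis pair. Its precursors are perbenzylated 8-vinyl-(+)-catechin, whose trioxygenated ring carries the C4 cation, and the symmetric bis(3-benzyloxyphenyl) acetal of 3,4-bis(benzyloxy)benzaldehyde.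

Key step: step 5

Assumption: the sense of induction of the chiral acid on the oxocarbenium ion pair cannot be predicted, so it is to be established in a pilot run.

Step 1
Reactants: 1 (+)-catechin, (2R,3S), dried
Product: 3 3,5,7,3',4'-penta-O-benzyl-(+)-catechin, via 5,7,3',4'-tetra-O-benzylcatechin 2 (not isolated)
Conditions: BnBr (6.5 equiv), K2CO3, DMF, 0 °C to rt; then NaH, 0 °C to rt, same flask
Reagents that add atoms: benzyl bromide, BrCc1ccccc1
Why: Williamson ether synthesis in two stages, in which carbonate caps the four phenols first, so the 4'-phenoxide that could epimerise C2 through a quinone methide is gone before NaH deprotonates the C3 alcohol, and neither stereocentre is touched.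

Step 2
Reactants: 3 penta-O-benzyl-(+)-catechin
Product: 4 8-bromo-3,5,7,3',4'-penta-O-benzyl-(+)-catechin
Conditions: NBS (1.0 equiv), CH2Cl2, −78 °C to 0 °C
Reagents that add atoms: N-bromosuccinimide, O=C1CCC(=O)N1Br
Why: Electrophilic aromatic bromination, in which C8 is the most nucleophilic free position of benzylated catechins, so one equivalent of NBS at low temperature should stop at the 8-bromide and leave ring B and the stereocentres alone.

Step 3
Reactants: 4 8-bromo-penta-O-benzyl-(+)-catechin
Product: 5 8-vinyl-3,5,7,3',4'-penta-O-benzyl-(+)-catechin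
Conditions: vinyl-Bpin, Pd(OAc)2 (5 mol %), SPhos (10 mol %), K3PO4, toluene/H2O, 80 °C; Et3N-deactivated silica
Reagents that add atoms: vinylboronic acid pinacol ester, C=CB1OC(C)(C)C(C)(C)O1
Why: Suzuki–Miyaura vinylation, in which the bulky electron-rich biaryl phosphine suits oxidative addition into an electron-rich, di-ortho-oxygenated aryl bromide, and the phosphate base spares the benzyl ethers and both stereocentres.

Step 4
Reactants: 6 3,4-bis(benzyloxy)benzaldehyde; 7 3-(benzyloxy)phenol (2.2 equiv)
Product: 10 3,4-bis(benzyloxy)benzaldehyde bis[3-(benzyloxy)phenyl] acetal, via 3,4-bis(benzyloxy)benzal chloride 8 (not isolated), via sodium 3-(benzyloxy)phenoxide 9 (not isolated)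
Conditions: 6, (COCl)2, Ph3PO (15 mol %), CHCl3, rt, concentrate; 7, NaH, DMF, 0 °C; combine at −20 °C to rt; crystallisation or Et3N-deactivated silica
Reagents that add atoms: oxalyl chloride, O=C(Cl)C(Cl)=O (chlorine of 8); sodium hydride, [Na+].[H-] (sodium of 9)
Why: Phosphine-oxide-catalysed deoxydichlorination of the aldehyde followed by a double Williamson-type substitution, in which the electron-rich benzal chloride ionises easily, so each chloride is replaced by phenoxide oxygen in DMF, and the acetal carbon bears two identical aryloxy groups and is no stereocentre.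

Step 5
Reactants: 5 8-vinyl-penta-O-benzyl-(+)-catechin; 10 bis[3-(benzyloxy)phenyl] acetal (1.3 equiv)
Product: 13 octa-O-benzyl-(2S,4S)-3',4',7-trihydroxyflavan-(4α→8)-(+)-catechin, via aryl oxocarbenium ion 11 (not isolated), via C4 benzylic cation 12 (not isolated)
Conditions: 3,3'-bis(2,4,6-triisopropylphenyl)-BINOL N-triflylphosphoramide (10 mol %, whichever enantiomer delivers 13), 4 Å MS, toluene/CH2Cl2, −60 °C, slow addition of 5, then to −20 °C; Et3N quench
Reagents that add atoms: none
Why: Proposed new method: the chiral acid protonates one aryloxy group of 10 and expels 3-(benzyloxy)phenol to give the aryl oxocarbenium ion 11 (a cationic 2-oxadiene) as a contact ion pair with the phosphoramidate, the CH2 terminus of 5 adds to its carbon (C2–C3 bond) to give cation 12, stabilised by the 5,7,8a-trioxygenated catechin ring, and the tethered aryl ether attacks C4 through its carbon ortho to O1 (C4–C4a bond) and loses the proton that regenerates the acid. The closest known reaction types are the Lewis-acid-promoted racemic oxa-Povarov reaction of aryl oxocarbenium ions with styrenes, the chiral-phosphoric-acid-catalysed Povarov reaction of styrenes and chiral-anion-directed additions to oxocarbenium ions, and only their combination is new. The one ring that closes, the pyran C ring, does so by intramolecular Friedel–Crafts alkylation in a 6-(enolendo)-exo-trig pattern, with the nucleophilic C4a=C8a bond inside and the quinone-methide-type C4=C8 bond outside the new ring. C2 is controlled by the chiral anion, which shields one face of planar 11, and little mismatch is expected because the nearest catechin stereocentre lies five bonds from the attacking CH2, while C4 is controlled by C2 through a chair-like closure with both aryl groups pseudo-equatorial (2,4-cis), and acid-reversible opening of the C2–O1 bond should leave only 2,4-cis adducts. The step needs Markovnikov addition (secured by the trialkoxyaryl group on the alkene), closure para rather than ortho to the 3-benzyloxy group (secured by crowding at the carbon between the two oxygens) and a single mode of ionisation (secured by the two identical aryloxy groups of 10). As 5 is enantiopure, the (2R,4R) adduct is a diastereomer of 13, and whatever forms of it is removed by chromatography.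

Step 6
Reactants: 13 octa-O-benzyl dimer
Product: 14 (2S,4S)-3',4',7-trihydroxyflavan-(4α→8)-(+)-catechin (CNP0227165.3)
Conditions: H2 (1 atm), Pd(OH)2/C, THF/MeOH/H2O, rt; filtration under argon, Sephadex LH-20, lyophilisation
Reagents that add atoms: none
Why: Catalytic hydrogenolysis removes all eight O-benzyl groups under neutral conditions of the kind that spare the cyclic C2–O1 benzylic ethers and the interflavan bond of benzylated proanthocyanidins, so the four stereocentres stay as set.

Compound list
1 | (+)-catechin, (2R,3S) | c1c(O)cc(O)c2c1O[C@H](c1ccc(O)c(O)c1)[C@@H](O)C2 | starting material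
2 | 5,7,3',4'-tetra-O-benzyl-(+)-catechin | c1c(OCc3ccccc3)cc(OCc3ccccc3)c2c1O[C@H](c1ccc(OCc3ccccc3)c(OCc3ccccc3)c1)[C@@H](O)C2 | intermediate
3 | 3,5,7,3',4'-penta-O-benzyl-(+)-catechin | c1c(OCc3ccccc3)cc(OCc3ccccc3)c2c1O[C@H](c1ccc(OCc3ccccc3)c(OCc3ccccc3)c1)[C@@H](OCc1ccccc1)C2 | intermediate
4 | 8-bromo-penta-O-benzyl-(+)-catechin | Brc1c(OCc3ccccc3)cc(OCc3ccccc3)c2c1O[C@H](c1ccc(OCc3ccccc3)c(OCc3ccccc3)c1)[C@@H](OCc1ccccc1)C2 | intermediate
5 | 8-vinyl-penta-O-benzyl-(+)-catechin | C=Cc1c(OCc3ccccc3)cc(OCc3ccccc3)c2c1O[C@H](c1ccc(OCc3ccccc3)c(OCc3ccccc3)c1)[C@@H](OCc1ccccc1)C2 | intermediate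
6 | 3,4-bis(benzyloxy)benzaldehyde | O=Cc1ccc(OCc2ccccc2)c(OCc2ccccc2)c1 | starting material
7 | 3-(benzyloxy)phenol | Oc1cccc(OCc2ccccc2)c1 | starting material
8 | 3,4-bis(benzyloxy)benzal chloride | ClC(Cl)c1ccc(OCc2ccccc2)c(OCc2ccccc2)c1 | intermediate
9 | sodium 3-(benzyloxy)phenoxide | [Na+].[O-]c1cccc(OCc2ccccc2)c1 | intermediate
10 | 3,4-bis(benzyloxy)benzaldehyde bis[3-(benzyloxy)phenyl] acetal | C(Oc1cccc(OCc2ccccc2)c1)(Oc1cccc(OCc2ccccc2)c1)c1ccc(OCc2ccccc2)c(OCc2ccccc2)c1 | intermediate
11 | [3-(benzyloxy)phenyl][3,4-bis(benzyloxy)benzylidene]oxonium ion | c1ccccc1COc1cccc([O+]=Cc2ccc(OCc3ccccc3)c(OCc3ccccc3)c2)c1 | intermediate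
12 | (3S)-3-aryloxy-3-aryl-1-(catechin-8-yl)propyl cation, cationic at the future C4 | c1ccccc1COc1cccc(c1)O[C@H](c1ccc(OCc3ccccc3)c(OCc3ccccc3)c1)C[CH+]c1c(OCc3ccccc3)cc(OCc3ccccc3)c2c1O[C@H](c1ccc(OCc3ccccc3)c(OCc3ccccc3)c1)[C@@H](OCc1ccccc1)C2 | intermediate
13 | octa-O-benzyl-(2S,4S)-3',4',7-trihydroxyflavan-(4α→8)-(+)-catechin | c1ccccc1COc1ccc2c(c1)O[C@H](c1ccc(OCc3ccccc3)c(OCc3ccccc3)c1)C[C@@H]2c1c(OCc3ccccc3)cc(OCc3ccccc3)c2c1O[C@H](c1ccc(OCc3ccccc3)c(OCc3ccccc3)c1)[C@@H](OCc1ccccc1)C2 | intermediate
14 | (2S,4S)-3',4',7-trihydroxyflavan-(4α→8)-(2R,3S)-catechin | Oc1ccc2c(c1)O[C@H](c1ccc(O)c(O)c1)C[C@@H]2c1c(O)cc(O)c2c1O[C@H](c1ccc(O)c(O)c1)[C@@H](O)C2 | target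

Total step count: 6. Longest linear sequence: 5 (steps 1, 2, 3, 5, 6).

Steps most likely to fail

Step 5 (labelled).
- What may go wrong: the ion pair may discriminate weakly between the two faces of 11. The Brønsted acid may protonate the styrene and start cationic oligomerisation. Cation 12 may lose a proton, or Friedel–Crafts attack of the catechin C6 position on 11 may compete.
- Fallback with known chemistry: induction is given up and the resident catechin stereocentres serve for resolution instead. It sets out from 5 and 10, which are combined under the established stoichiometric Lewis acid oxa-Povarov protocol (SnCl4, 2,6-di-tert-butylpyridine as proton trap, CH2Cl2, −78 °C).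
- This keeps free protons away from the alkene and should give both 2,4-cis adducts, namely 13 and the (2R,4R) diastereomer F1. The two are separated by chromatography or crystallisation, and the route is rejoined at 13.

Step 4.
- What may go wrong: the labile benzal chloride may hydrolyse or ionise prematurely. The ambident phenoxide may be alkylated at carbon. The acetal may be lost on acidic silica.
- The fallback reaches the same ion by oxidation of a robust ether. It sets out from 7, which is alkylated with commercial 3,4-bis(benzyloxy)benzyl chloride (ClCc1ccc(OCc2ccccc2)c(OCc2ccccc2)c1; K2CO3, DMF) to the aryl benzyl ether F2.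
- DDQ abstracts hydride from the 3,4-dialkoxybenzylic C–H in CH2Cl2/AcOH over 4 Å MS, and acetate capture gives the α-acetoxy ether F3, which is used crude.
- Under the step 5 catalyst F3 ionises by loss of acetic acid to the same ion 11, and the route is rejoined at 13.

Step 3.
- What may go wrong: oxidative addition into the hindered, electron-rich bromide may be slow, with protodebromination, and the acid-sensitive styrene may polymerise on work-up.
- The fallback builds the vinyl group by carbonyl olefination. It sets out from 4. Bromine–lithium exchange (n-BuLi, THF, −78 °C) gives the 8-lithio compound F4, and DMF converts it into the 8-carbaldehyde F5.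
- Wittig methylenation with methylenetriphenylphosphorane F6 (from MePPh3Br and KOt-Bu, THF, 0 °C) rejoins the route at 5.

Further compounds
F1 | step 5 | octa-O-benzyl-(2R,4R)-3',4',7-trihydroxyflavan-(4β→8)-(+)-catechin | c1ccccc1COc1ccc2c(c1)O[C@@H](c1ccc(OCc3ccccc3)c(OCc3ccccc3)c1)C[C@H]2c1c(OCc3ccccc3)cc(OCc3ccccc3)c2c1O[C@H](c1ccc(OCc3ccccc3)c(OCc3ccccc3)c1)[C@@H](OCc1ccccc1)C2
F2 | step 4 | 1-(benzyloxy)-3-{[3,4-bis(benzyloxy)benzyl]oxy}benzene | c1ccccc1COc1cccc(OCc2ccc(OCc3ccccc3)c(OCc3ccccc3)c2)c1
F3 | step 4 | [3,4-bis(benzyloxy)phenyl][3-(benzyloxy)phenoxy]methyl acetate (racemic) | CC(=O)OC(Oc1cccc(OCc2ccccc2)c1)c1ccc(OCc2ccccc2)c(OCc2ccccc2)c1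
F4 | step 3 | 8-lithio-penta-O-benzyl-(+)-catechin | [Li]c1c(OCc3ccccc3)cc(OCc3ccccc3)c2c1O[C@H](c1ccc(OCc3ccccc3)c(OCc3ccccc3)c1)[C@@H](OCc1ccccc1)C2
F5 | step 3 | penta-O-benzyl-(+)-catechin-8-carbaldehyde | O=Cc1c(OCc3ccccc3)cc(OCc3ccccc3)c2c1O[C@H](c1ccc(OCc3ccccc3)c(OCc3ccccc3)c1)[C@@H](OCc1ccccc1)C2
F6 | step 3 | methylenetriphenylphosphorane | C=P(c1ccccc1)(c1ccccc1)c1ccccc1
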